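The flavanone is cut at the aryl ether bond O1–C8a of ring C. Because O1 sits between the stereogenic C2 and the sp2 carbon C8a of ring A, the heterocycle can be stitched at the arene and C2 is a mere spectator. One copper-catalysed intramolecular O-arylation makes this bond, closes ring C and hands on, with retention, the C2 configuration installed earlier by asymmetric ketone reduction. The cyclisation substrate is the hepta-O-benzyl (S,S)-1,3-diol 15: its C2 carbinol bears ring B with the apigenin unit at C5', its C4 carbinol a 2-bromo-4,6-bis(benzyloxy)phenyl group. C4 oxidation and hydrogenolysis finish; base-labile 2'-hydroxychalcones are avoided throughout.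

Key step: step 12

Remarks
- Numbering: flavanone atoms are unprimed (benzo ring A, pyranone ring C). The catechol ring B is primed. Flavone atoms are double-primed (benzo ring D, pyrone ring E, 4-oxyphenyl ring F). Open-chain intermediates carry the numbers of the atoms they become. Bn = benzyl.
- Assumption: the C5'–C8'' biaryl axis has three ortho oxygen substituents and one ortho hydrogen, as in amentoflavone. It is taken to rotate at room temperature and is not treated as a stereogenic element.
- Ring B enters as the catalogue catechol aldehyde 4, so no methyl ether has to be removed later.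
- Ring A is C-acetylated as the free resorcinol and benzylated afterwards, because Lewis acids would strip or shift benzyl groups.
- The diketone is made by aldol addition and oxidation, so the flavone never meets excess strong base.
- The two carbonyl groups are reduced separately. The ruthenium catalyst should accept only the unhindered C2 carbonyl, so the doubly ortho-substituted C4 carbonyl is reduced by hydroxyl-directed hydride delivery.

Step 1
Reactants: 1 apigenin
Product: 2 5,7-bis(benzyloxy)-2-[4-(benzyloxy)phenyl]-4H-chromen-4-one (tri-O-benzylapigenin)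
Conditions: BnBr (4.5 equiv), K2CO3 (6 equiv), DMF, 80 °C
Reagents that add atoms: benzyl bromide, BrCc1ccccc1
Why: Williamson etherification in which excess halide and heat also alkylate the chelated 5''-OH, while carbonate is too weak a base to open the pyrone ring E.

Step 2
Reactants: 2 tri-O-benzylapigenin
Product: 3 5,7-bis(benzyloxy)-2-[4-(benzyloxy)phenyl]-8-iodo-4H-chromen-4-one
Conditions: NIS (1.1 equiv), CF3CO2H (0.3 equiv), CH2Cl2/MeCN, 0 °C to rt, dark
Reagents that add atoms: N-iodosuccinimide, O=C1CCC(=O)N1I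
Why: Electrophilic aromatic iodination, which in fully O-alkylated 5,7-dioxygenated flavones goes to C8'' because C6'' is squeezed between two benzyloxy groups and ring F and C3'' are far less activated.

Step 3
Reactants: 4 3-bromo-4,5-dihydroxybenzaldehyde
Product: 5 3,4-bis(benzyloxy)-5-bromobenzaldehyde
Conditions: BnBr (2.4 equiv), K2CO3 (3 equiv), DMF, 50 °C
Reagents that add atoms: benzyl bromide, BrCc1ccccc1
Why: Williamson etherification of both catechol hydroxyls, with aldehyde and aryl bromide inert to carbonate.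

Step 4
Reactants: 5 3,4-bis(benzyloxy)-5-bromobenzaldehyde
Product: 6 3,4-bis(benzyloxy)-5-(4,4,5,5-tetramethyl-1,3,2-dioxaborolan-2-yl)benzaldehyde
Conditions: B2pin2 (1.2 equiv), Pd(dppf)Cl2 (3 mol %), KOAc (3 equiv), dioxane, 90 °C
Reagents that add atoms: bis(pinacolato)diboron, CC1(C)OB(OC1(C)C)B1OC(C)(C)C(C)(C)O1
Why: Miyaura borylation, which tolerates aldehydes and puts boron on the partner with only one ortho oxygen, the one less prone to protodeboronation.

Step 5
Reactants: 3 8-iodo-tri-O-benzylapigenin; 6 ring-B pinacol boronate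
Product: 7 3,4-bis(benzyloxy)-5-(tri-O-benzylapigenin-8-yl)benzaldehyde (biaryl aldehyde, C5'–C8'' bond)
Conditions: Pd(OAc)2 (5 mol %), SPhos (10 mol %), K3PO4 (3 equiv), toluene/H2O 10:1, 90 °C
Reagents that add atoms: none
Why: Suzuki–Miyaura coupling with the same ortho pattern as the established 3',8''-biflavone couplings, a bulky biarylphosphine on zerovalent palladium easing the formation of the tri-ortho-substituted biaryl.

Step 6
Reactants: 8 5-bromoresorcinol
Product: 9 1-(2-bromo-4,6-dihydroxyphenyl)ethanone
Conditions: AcOH (2 equiv), BF3·OEt2 (5 equiv), 90 °C; then H2O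
Reagents that add atoms: acetic acid, CC(=O)O
Why: Nencki-type Friedel–Crafts C-acylation of a resorcinol, which as with orcinol attacks the position para to one hydroxyl and ortho to the other and not the crowded carbon between the two hydroxyls, so the acetyl group lands next to bromine.

Step 7
Reactants: 9 1-(2-bromo-4,6-dihydroxyphenyl)ethanone
Product: 10 1-[2,4-bis(benzyloxy)-6-bromophenyl]ethanone
Conditions: BnBr (2.5 equiv), K2CO3 (3 equiv), DMF, 60 °C
Reagents that add atoms: benzyl bromide, BrCc1ccccc1
Why: Williamson etherification, warm enough to alkylate the hydroxyl that is hydrogen-bonded to the ketone.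

Step 8
Reactants: 10 1-[2,4-bis(benzyloxy)-6-bromophenyl]ethanone; 7 biaryl aldehyde
Product: 12 racemic 1-[2,4-bis(benzyloxy)-6-bromophenyl]-3-hydroxy-3-[3,4-bis(benzyloxy)-5-(tri-O-benzylapigenin-8-yl)phenyl]propan-1-one, via lithium enolate 11 (not isolated)
Conditions: 10 (1.2 equiv), LiN(SiMe3)2 (1.15 equiv), THF, −78 °C; then 7 (1.0 equiv), THF, −78 °C; AcOH quench at −78 °C
Reagents that add atoms: none
Why: Lithium enolate aldol addition forming C2–C3, in which the preformed enolate finds the aldehyde as by far the best electrophile, no free amide base reaches the flavone, and the racemic C2 carbinol is erased in the next step.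

Step 9
Reactants: 12 racemic aldol
Product: 13 1-[2,4-bis(benzyloxy)-6-bromophenyl]-3-[3,4-bis(benzyloxy)-5-(tri-O-benzylapigenin-8-yl)phenyl]propane-1,3-dione (largely enolised)
Conditions: IBX (2.5 equiv), EtOAc, 75 °C
Reagents that add atoms: none
Why: IBX oxidation of a β-hydroxy ketone to the β-diketone, a heterogeneous neutral procedure that avoids over-oxidation at C3 and leaves aryl benzyl ethers alone.

Step 10
Reactants: 13 1,3-diketone
Product: 14 (3S)-1-[2,4-bis(benzyloxy)-6-bromophenyl]-3-hydroxy-3-[3,4-bis(benzyloxy)-5-(tri-O-benzylapigenin-8-yl)phenyl]propan-1-one (C2 is S)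
Conditions: RuCl(p-cymene)[(S,S)-TsDPEN] (3 mol %), HCO2H/Et3N 5:2, CH2Cl2, 30 °C
Reagents that add atoms: none
Why: Noyori–Ikariya asymmetric transfer hydrogenation in which the (S,S)-catalyst passes Ru–H and N–H to the Re face of the unhindered ring-B carbonyl with the aryl group next to the cymene ligand, setting C2 as S, while the C4 carbonyl is screened on both faces by the ortho Br and OBn of the twisted ring A and the vinylogous ester of ring E is too electron-rich to react.

Step 11
Reactants: 14 (S)-β-hydroxy ketone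
Product: 15 (1S,3S)-1-[2,4-bis(benzyloxy)-6-bromophenyl]-3-[3,4-bis(benzyloxy)-5-(tri-O-benzylapigenin-8-yl)phenyl]propane-1,3-diol (anti; C4 is S, C2 is S)
Conditions: Me4NBH(OAc)3 (6 equiv), MeCN/AcOH 3:1, −30 to 0 °C; aq NaHCO3 work-up
Reagents that add atoms: none
Why: Evans–Saksena reduction in which the C2 hydroxyl replaces an acetate on boron and hydride is delivered intramolecularly through a chair-like six-membered transition state, giving the 1,3-anti diol and so C4 as S, the mild reagent ignoring the ring-E carbonyl and the low temperature sparing the acid-sensitive C4 carbinol.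

Step 12
Reactants: 15 (S,S)-1,3-diol aryl bromide
Product: 16 (2S,4S)-hepta-O-benzyl flavan-4-ol (2,4-cis)
Conditions: CuI (20 mol %), 3,4,7,8-tetramethyl-1,10-phenanthroline (40 mol %), Cs2CO3 (2.5 equiv), 4 Å MS, degassed toluene (0.02 M), 110 °C, Ar
Reagents that add atoms: none
Why: Cs2CO3 forms the C2 alkoxide, which binds phenanthroline-ligated monovalent copper; the metal then inserts into the nearby C8a–Br bond to give a seven-membered trivalent cupracycle, and C–O reductive elimination releases 16 and the catalyst. The closest known reaction is the Ullmann-type intramolecular O-arylation of secondary alcohols with aryl bromides that is established for chromans. Ring C closes as a six-membered ring by exo attack of O1 on the sp2 carbon C8a with bromide leaving outside the ring, and the anti diol places the 2-aryl and 4-hydroxy groups both pseudo-equatorial. No stereocentre is created, since none of the bonds C2–O1, C2–H, C2–C3 and C2–C1' takes part and copper alkoxides are reluctant to lose a β-hydride, so C2 and C4 both remain S. The step needs selection between two hydroxyls, which ring size provides because closure through the C4 oxygen would give a strained benzoxete, while dilution suppresses intermolecular etherification and the C–Br carbon, meta to both benzyloxy groups, is not deactivated by resonance. Oxygen must be excluded because copper–phenanthroline with O2 oxidises benzylic alcohols, whereas flavone and benzyl ethers tolerate anhydrous carbonate.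

Step 13
Reactants: 16 (2S,4S)-flavan-4-ol
Product: 17 (2S)-hepta-O-benzyl flavanone
Conditions: Dess–Martin periodinane (1.3 equiv), NaHCO3 (5 equiv), CH2Cl2, 0 °C to rt
Reagents that add atoms: none
Why: Dess–Martin oxidation of the secondary benzylic C4 carbinol under buffered conditions that neither ionise the electron-rich flavan-4-ol nor open ring C by β-elimination, so C2 stays S.

Step 14
Reactants: 17 (2S)-hepta-O-benzyl flavanone
Product: 18 target, (2S)-5,7,3',4'-tetrahydroxy-5'-(apigenin-8-yl)flavanone
Conditions: H2 (1 atm), 10% Pd/C, THF/MeOH 1:1, rt, stopped when uptake ends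
Reagents that add atoms: none
Why: Catalytic hydrogenolysis of seven aryl benzyl ethers under neutral conditions, under which the ring-E enone, the C4 ketone and the cyclic C2–O1 benzylic ether react much more slowly and no acid or base is present that could open ring C and racemise C2.

Compound list
1 | apigenin | O=c1cc(-c2ccc(O)cc2)oc2cc(O)cc(O)c12 | starting material
2 | tri-O-benzylapigenin | O=c1cc(-c2ccc(OCc3ccccc3)cc2)oc2cc(OCc3ccccc3)cc(OCc3ccccc3)c12 | intermediate
3 | 8-iodo-tri-O-benzylapigenin | O=c1cc(-c2ccc(OCc3ccccc3)cc2)oc2c(I)c(OCc3ccccc3)cc(OCc3ccccc3)c12 | intermediate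
4 | 3-bromo-4,5-dihydroxybenzaldehyde | O=Cc1cc(O)c(O)c(Br)c1 | starting material
5 | 3,4-bis(benzyloxy)-5-bromobenzaldehyde | O=Cc1cc(OCc2ccccc2)c(OCc2ccccc2)c(Br)c1 | intermediate
6 | 3,4-bis(benzyloxy)-5-(pinacolboryl)benzaldehyde | O=Cc1cc(OCc2ccccc2)c(OCc2ccccc2)c(B2OC(C)(C)C(C)(C)O2)c1 | intermediate
7 | biaryl aldehyde | O=Cc2cc(OCc9ccccc9)c(OCc9ccccc9)c(-c3c(OCc9ccccc9)cc(OCc9ccccc9)c4c(=O)cc(-c5ccc(OCc9ccccc9)cc5)oc34)c2 | intermediate
8 | 5-bromoresorcinol | Oc1cc(O)cc(Br)c1 | starting material
9 | 1-(2-bromo-4,6-dihydroxyphenyl)ethanone | CC(=O)c1c(Br)cc(O)cc1O | intermediate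
10 | 1-[2,4-bis(benzyloxy)-6-bromophenyl]ethanone | CC(=O)c1c(Br)cc(OCc2ccccc2)cc1OCc1ccccc1 | intermediate
11 | lithium enolate of 10 | [Li]OC(=C)c1c(Br)cc(OCc2ccccc2)cc1OCc1ccccc1 | intermediate
12 | racemic aldol (β-hydroxy ketone) | O=C(CC(O)c2cc(OCc9ccccc9)c(OCc9ccccc9)c(-c3c(OCc9ccccc9)cc(OCc9ccccc9)c4c(=O)cc(-c5ccc(OCc9ccccc9)cc5)oc34)c2)c1c(Br)cc(OCc9ccccc9)cc1OCc9ccccc9 | intermediate
13 | 1,3-diketone | O=C(CC(=O)c2cc(OCc9ccccc9)c(OCc9ccccc9)c(-c3c(OCc9ccccc9)cc(OCc9ccccc9)c4c(=O)cc(-c5ccc(OCc9ccccc9)cc5)oc34)c2)c1c(Br)cc(OCc9ccccc9)cc1OCc9ccccc9 | intermediate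
14 | (S)-β-hydroxy ketone | O=C(C[C@H](O)c2cc(OCc9ccccc9)c(OCc9ccccc9)c(-c3c(OCc9ccccc9)cc(OCc9ccccc9)c4c(=O)cc(-c5ccc(OCc9ccccc9)cc5)oc34)c2)c1c(Br)cc(OCc9ccccc9)cc1OCc9ccccc9 | intermediate
15 | (S,S)-1,3-diol aryl bromide | O[C@@H](C[C@H](O)c2cc(OCc9ccccc9)c(OCc9ccccc9)c(-c3c(OCc9ccccc9)cc(OCc9ccccc9)c4c(=O)cc(-c5ccc(OCc9ccccc9)cc5)oc34)c2)c1c(Br)cc(OCc9ccccc9)cc1OCc9ccccc9 | intermediate
16 | (2S,4S)-hepta-O-benzyl flavan-4-ol | O[C@H]1C[C@@H](c2cc(OCc9ccccc9)c(OCc9ccccc9)c(-c3c(OCc9ccccc9)cc(OCc9ccccc9)c4c(=O)cc(-c5ccc(OCc9ccccc9)cc5)oc34)c2)Oc2cc(OCc9ccccc9)cc(OCc9ccccc9)c21 | intermediate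
17 | (2S)-hepta-O-benzyl flavanone | O=C1C[C@@H](c2cc(OCc9ccccc9)c(OCc9ccccc9)c(-c3c(OCc9ccccc9)cc(OCc9ccccc9)c4c(=O)cc(-c5ccc(OCc9ccccc9)cc5)oc34)c2)Oc2cc(OCc9ccccc9)cc(OCc9ccccc9)c21 | intermediate
18 | CNP0204144.1 | O=C1C[C@@H](c2cc(O)c(O)c(-c3c(O)cc(O)c4c(=O)cc(-c5ccc(O)cc5)oc34)c2)Oc2cc(O)cc(O)c21 | target

Total step count: 14. Longest linear sequence: 10 steps (1, 2, 5, 8, 9, 10, 11, 12, 13, 14, from apigenin).

Steps most likely to fail

Step 12.
- What may go wrong: the 1,3-diolate may tie up copper, the bromide may be lost by protodehalogenation, or traces of oxygen may oxidise the carbinols before the C–O bond forms.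
- Fallback: give up the aryl C–O closure and resolve the racemic flavanone. The fallback sets out from aldehyde 7. Claisen–Schmidt condensation with purchased 1-[2,4-bis(benzyloxy)-6-hydroxyphenyl]ethanone (CC(=O)c1c(O)cc(OCc2ccccc2)cc1OCc1ccccc1; KOH, EtOH/THF, rt) should give the 2'-hydroxychalcone F1. NaOAc in refluxing EtOH should close it by oxa-Michael addition to the racemic hepta-O-benzyl flavanone F2. Kinetic resolution by transfer hydrogenation with RuCl(p-cymene)[(R,R)-TsDPEN] in HCO2H/Et3N, stopped near half conversion, should reduce the 2R enantiomer to the (2R,4R)-flavan-4-ol F3. The 2S ketone is left untouched, and the route is rejoined at 17. At most half of the material is usable.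

Step 10.
- What may go wrong: turnover may be slow because the substrate is strongly enolised and can bind ruthenium as a diketonate, and facial selectivity may be eroded.
- Fallback: obtain the carbinol by resolution instead of reduction. The fallback sets out from racemic aldol 12 and bypasses steps 9 and 10. Acylative kinetic resolution uses (R)-benzotetramisole (5 mol %), propionic anhydride (0.6 equiv) and iPr2NEt in CHCl3 at 0 °C. From the aryl-stacking model this catalyst antipode is expected to esterify the R carbinol faster, giving the (R)-propionate F4. The S alcohol stays unreacted, and the route is rejoined at 14 after chromatography.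

Step 11.
- What may go wrong: hydride transfer to the C4 carbonyl may be too slow because both faces are shielded by the ortho substituents of ring A, and the electron-rich C4 carbinol may ionise in acetic acid.
- Fallback: switch to the syn series under non-acidic conditions. The fallback sets out from 14. Narasaka–Prasad reduction (Et2BOMe, then NaBH4, THF/MeOH, −78 °C, boron removed by co-evaporation with MeOH) attacks the boron-activated chelate with external hydride and should give the syn (2S,4R)-diol F5. The copper conditions of step 12 should close it to the 2,4-trans (2S,4R)-flavan-4-ol F6. Dess–Martin oxidation removes the C4 stereocentre, and the route is rejoined at 17.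

Further compounds
F1 | step 12 | (E)-2'-hydroxychalcone from 7 | O=C(/C=C/c2cc(OCc9ccccc9)c(OCc9ccccc9)c(-c3c(OCc9ccccc9)cc(OCc9ccccc9)c4c(=O)cc(-c5ccc(OCc9ccccc9)cc5)oc34)c2)c1c(O)cc(OCc9ccccc9)cc1OCc9ccccc9
F2 | step 12 | racemic hepta-O-benzyl flavanone | O=C1CC(c2cc(OCc9ccccc9)c(OCc9ccccc9)c(-c3c(OCc9ccccc9)cc(OCc9ccccc9)c4c(=O)cc(-c5ccc(OCc9ccccc9)cc5)oc34)c2)Oc2cc(OCc9ccccc9)cc(OCc9ccccc9)c21
F3 | step 12 | (2R,4R)-hepta-O-benzyl flavan-4-ol | O[C@@H]1C[C@H](c2cc(OCc9ccccc9)c(OCc9ccccc9)c(-c3c(OCc9ccccc9)cc(OCc9ccccc9)c4c(=O)cc(-c5ccc(OCc9ccccc9)cc5)oc34)c2)Oc2cc(OCc9ccccc9)cc(OCc9ccccc9)c21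
F4 | step 10 | (R)-propionate of aldol 12 | O=C(C[C@@H](OC(=O)CC)c2cc(OCc9ccccc9)c(OCc9ccccc9)c(-c3c(OCc9ccccc9)cc(OCc9ccccc9)c4c(=O)cc(-c5ccc(OCc9ccccc9)cc5)oc34)c2)c1c(Br)cc(OCc9ccccc9)cc1OCc9ccccc9
F5 | step 11 | syn (2S,4R)-1,3-diol aryl bromide | O[C@H](C[C@H](O)c2cc(OCc9ccccc9)c(OCc9ccccc9)c(-c3c(OCc9ccccc9)cc(OCc9ccccc9)c4c(=O)cc(-c5ccc(OCc9ccccc9)cc5)oc34)c2)c1c(Br)cc(OCc9ccccc9)cc1OCc9ccccc9
F6 | step 11 | (2S,4R)-hepta-O-benzyl flavan-4-ol (2,4-trans) | O[C@@H]1C[C@@H](c2cc(OCc9ccccc9)c(OCc9ccccc9)c(-c3c(OCc9ccccc9)cc(OCc9ccccc9)c4c(=O)cc(-c5ccc(OCc9ccccc9)cc5)oc34)c2)Oc2cc(OCc9ccccc9)cc(OCc9ccccc9)c21
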